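The earlier runs and the new flask are calculated with constants of no real substance.

Saturday's run climbs slowly and then fast, and two of us read that climb differently.

| flask | X | G | L | temperature | remark | time |
|---|---|---|---|---|---|---|
| Saturday's | 0.80 M | 0.016 M | 0.5 mol% | 12 °C | run made earlier |  |
| Thursday's | 0.80 M | 0.016 M | 2 mol% | 29 °C | run made earlier |  |
| north-east | 0.80 M | 0.0160 M | 1 mol% | 35 °C |  | 1.5 h |
| north | 0.80 M | 0.0160 M | 1 mol% | 5 °C |  | 1.5 h |

| Saturday's: time / h | Saturday's: Q / % | Thursday's: time / min | Thursday's: Q / % |
|---|---|---|---|
| 0.417 | 12 | 20.0 | 94 |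
| 0.833 | 41 | 40.0 | 98 |
| 1.33 | 68 | 50.0 | 99 |
| 2.50 | 94 | 80.0 | 97 |
| 5.00 | 96 | 90.0 | 99 |

(standard deviation of a reading: 1.5 percentage points)

- what was read earlier has a scatter of 1.5 percentage points, one standard deviation

* the flask with the highest amount of Q, in percent of the X charged ("all alike" if they lie within 1.5 percentage points) (north-east / north / all alike)
* final Q, as a percentage of the X charged, in north-east
* final Q, as a percentage of the X charged, in north

We agree that the late readings level off, near 98.0% of the X charged. That figure is my own reckoning: it is what stays if each G takes one X. We part on the way up.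

The forecast sees a lag and “then roughly first-order growth”. It names north-east as the richer flask, with 98% there and 73% in north.

I hold that the rate itself keeps growing in step with time. Then minus the logarithm of the fraction of the ceiling still unmade grows with the squared time. So I divide the time by the square root of that number. This is the ramp time, read from Saturday's run at 0.833 h as 1.13 h. At half that time it reads 1.15 h, and a growing rate asks for the same number.

Thursday's first reading gives a ramp time of 0.186 h. That run is hotter and more heavily loaded, and these two runs cannot part the two settings. My guess is that one over the squared ramp time follows the square root of the loading, and I put the remainder on temperature.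

For north I reckon a ramp time of 1.73 h, and so Q of 51.6%, less than the forecast's number. For north-east I reckon 0.133 h, far under the 1.5 h allowed, which puts that flask at the ceiling.

The flask with more Q is north-east, at 98.0%, while north gives 44.1%, which is 29 percentage points below the forecast.

    X + L → Z + Q (k = 0.0200 M⁻¹ min⁻¹, Ea = 70.0 kJ mol⁻¹)
    X + Z → Q + Z, rate k2*[Z]*[X] (k = 10.0 M⁻¹ min⁻¹, Ea = 48.0 kJ mol⁻¹)
    2 L ⇌ E (K = 3200 M⁻¹, k = 540 M⁻¹ min⁻¹, Ea = 40.0 kJ mol⁻¹, ΔH = −47.0 kJ mol⁻¹)
    G + X → J (k = 2.40 M⁻¹ min⁻¹, Ea = 66.0 kJ mol⁻¹)
    (constants at 5 °C)

In north the half-life of X by X + Z → Q + Z is 1.4 h at 0.940 h and shorter, 0.98 h, at 1.50 h, while by X + L → Z + Q it is 25 d at 0.940 h. North's end gives a ramp time of 1.94 h, above Saturday's 1.13 h and my 1.73 h. The forecast's plateau stands where time suffices: north-east holds 98.0%, and north reaches 98.0% after 15.0 h. Carried by my loading rule to a neighbour of north with 1.7 mol% of L, north's ramp time gives 53.0%, and that neighbour stands at 52.8%.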